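The triacontanoyl chain is disconnected at C6–C7, an unactivated CH2–CH2 bond deep in the unbranched polymethylene chain. Tyrosol and 6-bromohexanoic acid give a bromo ester that already holds C1–C6, the ester and the free 4-hydroxyphenyl ring. The α-olefin 1-tetracosene supplies C7–C30. In one flask, 9-BBN turns the olefin's terminal carbon into a primary alkylborane, and Pd/PCy3 couples it with the primary C6–Br bond (alkyl–alkyl Suzuki–Miyaura). This single operation joins both halves and ends the synthesis without protecting groups. It exploits the fact that C6 and C7 are both unhindered primary termini once cut, and that the ester at C1 and the phenol ring lie remote from the reacting carbon.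

Key step: step 2

Remark: the target has no stereocentre and no stereogenic double bond and is therefore achiral, so no step has to control configuration; acyl carbons are numbered from the ester carbonyl (C1) to the methyl end (C30).

Step 1
Reactants: 1 tyrosol [4-(2-hydroxyethyl)phenol]; 2 6-bromohexanoic acid
Product: 3 4-hydroxyphenethyl 6-bromohexanoate
Conditions: Novozym 435 (immobilised CAL-B), 4 Å MS, MTBE, 45 °C
Reagents that add atoms: none
Why: Lipase-catalysed esterification via the acyl-enzyme of 2 is chemoselective for the unhindered primary aliphatic OH of 1 over the phenolic OH, runs in a neutral medium that leaves the primary C–Br bond untouched, and is driven forward by removal of water on the sieves.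

Step 2
Reactants: 3 4-hydroxyphenethyl 6-bromohexanoate; 4 1-tetracosene; 5 9-borabicyclo[3.3.1]nonane (9-BBN-H)
Product: 7 basalethanolide B (4-hydroxyphenethyl triacontanoate), via B-tetracosyl-9-BBN 6 (not isolated)
Conditions: (i) 4 (1.5 equiv), 5 (0.5 M in THF, 1.4 equiv), THF, rt → 40 °C; (ii) 3 (1.0 equiv), Pd(OAc)2 (4 mol %), PCy3 (8 mol %), K3PO4·H2O (2.5 equiv), THF, rt; aq NH4Cl work-up
Reagents that add atoms: none
Why: 9-BBN-H adds to the terminal C=C of 4 through a concerted four-centre syn hydroboration whose steric demand places boron on the CH2 terminus (future C7) and gives the primary borane 6, the slight deficit of 5 leaving no B–H to react with the phenol. After 3, base and catalyst are added, electron-rich Pd(0)(PCy3)2 enters the primary C6–Br bond by SN2-type oxidative addition, the hydroxide-activated borate of 6 hands over its primary tetracosyl group rather than a secondary bicyclic B–C bond, and reductive elimination forms C6–C7. The closest known reaction type is the room-temperature alkyl–alkyl (B-alkyl) Suzuki–Miyaura coupling of unactivated primary alkyl bromides that carry β-hydrogens, which is established for ester-bearing bromides. No ring is closed and no stereocentre is formed. The step needs coupling to outrun β-hydride elimination, which the bulky, strongly donating PCy3 secures, and it needs the C–Br bond to meet palladium rather than the phenoxide oxygen, which THF as a poorly ionising solvent, the sparingly soluble base and reversible binding of the phenoxide to the excess Lewis-acidic borane should favour. Because the pathway is two-electron, no free alkyl radical arises that the weak phenolic O–H could quench, and the alkyl ester at C1 is inert to K3PO4·H2O at room temperature.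

Compound list
1 | tyrosol, 4-(2-hydroxyethyl)phenol | OCCc1ccc(O)cc1 | starting material
2 | 6-bromohexanoic acid | OC(=O)CCCCCBr | starting material
3 | 4-hydroxyphenethyl 6-bromohexanoate | BrCCCCCC(=O)OCCc1ccc(O)cc1 | intermediate
4 | 1-tetracosene (C24 α-olefin) | CCCCCCCCCCCCCCCCCCCCCCC=C | starting material
5 | 9-borabicyclo[3.3.1]nonane, 9-BBN-H (written as the monomer) | B1C2CCCC1CCC2 | starting material
6 | B-tetracosyl-9-BBN, 9-tetracosyl-9-borabicyclo[3.3.1]nonane (not isolated) | CCCCCCCCCCCCCCCCCCCCCCCCB1C2CCCC1CCC2 | intermediate
7 | basalethanolide B, 4-hydroxyphenethyl triacontanoate (C38H68O3, achiral) | CCCCCCCCCCCCCCCCCCCCCCCCCCCCCC(=O)OCCc1ccc(O)cc1 | target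

Total step count: 2
Longest linear sequence: 2 steps (1 → 3 → 7)

Steps most likely to fail (the route has only two steps, so both are ranked):

1. Step 2. The phenol is deprotonated under the coupling conditions. The phenoxide may then O-alkylate the primary bromide of another molecule, giving ether-linked oligomers. It may also sequester borane or base, which would slow transmetalation enough for β-hydride elimination and hydrodebromination of the alkylpalladium species to take over.
Fallback: the acidic O–H is taken out of the coupling by a bought-in benzyl mask, which turns the protecting-group-free endgame into a protect–couple–release sequence. The fallback sets out from 2. Acid 2 is esterified (EDC·HCl, cat. DMAP, CH2Cl2, 0 °C → rt) with commercial 2-[4-(benzyloxy)phenyl]ethanol F1 to give 4-(benzyloxy)phenethyl 6-bromohexanoate F2. F2 is coupled with borane 6 (prepared from 4 and 5 as in step 2) under Pd(OAc)2/PCy3/K3PO4·H2O in THF at rt to give 4-(benzyloxy)phenethyl triacontanoate F3. Hydrogenolysis of the benzyl aryl ether (H2, Pd/C, THF–EtOAc, 40 °C) leaves the homobenzylic ester intact and comes back to the route at 7.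

2. Step 1. Conversion may stall because water is removed inefficiently or because tyrosol dissolves poorly in the ether solvent. Long reaction times could also erode chemoselectivity through slow acylation of the phenol.
Fallback: the alcohol is activated instead of the acid, by a Mitsunobu esterification (PPh3, DIAD, THF, 0 °C → rt). Only the aliphatic OH of 1 forms an alkoxyphosphonium ion, and the carboxylic acid 2 is far more acidic than the phenol, so it acts as the pronucleophile. The fallback sets out from 1 and 2, comes back to the route at 3, and makes no new compound (F0).

Further compounds
F1 | step 2 | 2-[4-(benzyloxy)phenyl]ethanol (purchased) | OCCc1ccc(OCc2ccccc2)cc1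
F2 | step 2 | 4-(benzyloxy)phenethyl 6-bromohexanoate | BrCCCCCC(=O)OCCc1ccc(OCc2ccccc2)cc1
F3 | step 2 | 4-(benzyloxy)phenethyl triacontanoate | CCCCCCCCCCCCCCCCCCCCCCCCCCCCCC(=O)OCCc1ccc(OCc2ccccc2)cc1
F0 | step 1 | none | none
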